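The ratio I carry is the length gain g = 1/f, where f is the loading of Z on E. If each Z begins one chain, g times the fraction of charged E found as D is the average chain length (number-average degree of polymerization).

| flask | E | Q | Z | remark | time |
|---|---|---|---|---|---|
| north | 1 M | 1.5 M | 1.3 mol% | run made earlier |  |
| beta | 1.5 M | 1.50 M | 1.3 mol% |  | 2.0 d |
| zeta | 1.5 M | 1.50 M | 0.3 mol% |  | 2.0 d |

north run (percent of the E charged): time / h: D / % = 2.50: 0.5; 4.00: 1.5; 5.00: 2.2; 8.00: 3.8; 12.0: 7.9; 20.0: 14.0; 30.0: 18.4

(standard deviation of a reading: 0.5 percentage points)

- the average divides the monomer in chains by the number of chains begun, living and dead together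
- the earlier runs do not show the number of chains; that part of a forecast is a guess
- no earlier run changes the charge of Z; that part of a forecast is a guess

1. which of the two ends with the longer chains by the average number of monomer units in a chain (chains begun, living or dead) ("neither" if they lie within 10%) (beta / zeta / neither)
2. average number of monomer units in a chain (chains begun, living or dead) at the end, beta
3. average number of monomer units in a chain (chains begun, living or dead) at the end, zeta

At the north run's loading, which beta shares, g = 76.9, so the last north reading, at 30.0 h, reads as 14.2 units per chain if each Z has begun a chain by then.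

Carrying the last north slope on to 2.0 d gives D of 26.3%. I scale this by 1.50, the ratio of the E charges, since at equal loading beta holds that much more Z per litre than north. That gives 39.5% and my estimate of 30.4 units for beta.

Zeta has g = 333, so it ends longer by more than 10% if D in beta stays below 3.94 times D in zeta. I expect that, but no earlier run changes Z, so it is a guess.

The forecast says zeta, with 28 for beta and 45 for zeta: “Zeta is probably longer”.

The flasks give zeta, with 27.0 for beta and 35.0 for zeta, and D in beta is 3.32 times D in zeta, less than 3.94.

    Q + E → L (k = 0.0110 M⁻¹ h⁻¹)
    E + Z → X + D (k = 0.150 M⁻¹ h⁻¹)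
    E + X → D + X, rate k3*[X]*[E] (k = 1.10 M⁻¹ h⁻¹)
    E → J (k = 3.00 × 10⁻⁵ h⁻¹)
    E → G (k = 0.0130 h⁻¹)

In beta, the step from E to D uses E 1.5 times as fast as the step from Q + E to L at 0.686 d and 1.8 times as fast at 2.00 d, and beta ends with L at 28.1% and D at 34.7% of the E charged, a D that g turns into 26.7 units. The neighbour of beta charged with 0.38 M of Q keeps the same loading and so the same g, and it ends with L at 8.22% and D at 42.8%, a D that g turns into 32.9 units.

(The earlier runs and the new flask were computed on assumed constants; noise was put on by code.)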